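**Strategy.** Each quinone ring is numbered C1 (C=O), C2 (OH), C3 (CH3), C4 (C=O), C5 (axis), C6 (arylethyl). The plan treats C4 as carbon monoxide. It treats the C6=C5–C5'=C6' array shared by the two rings as an (E,E)-diene grown from glyoxal, so the congested C5–C5' axis is present before any ring exists. A single rhodium-catalysed double [5+1] carbonylation forges C3–C4 and C4–C5 in both halves, closes both six-membered rings and sets oxygen at C2 and C4. Its precursor is an acyclic symmetric diene carrying at each end a secondary pivalate flanked by a terminal alkyne. Directed C3 methylation and oxidation at C1 finish the synthesis.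

Key step: step 6

Remark on the chemistry: the target SMILES holds no stereocentre and defines no configuration at the C5–C5' axis, so the axis is made racemic. The Why lines use the quinone numbering. In the biphenyl names, locants 1, 2, 3, 4, 5, 6 correspond to C5, C4, C3, C2, C1, C6.

Step 1
Reactants: 1 triethyl phosphonoacetate; 2 2-(2-methoxyphenyl)ethyl bromide
Product: 3 ethyl 2-(diethoxyphosphoryl)-4-(2-methoxyphenyl)butanoate (racemic)
Conditions: NaH, DMF, 0 °C; then 2, NaI (cat.), 60 °C
Reagents that add atoms: none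
Why: SN2 alkylation of the sodium phosphonoacetate carbanion (malonate-type alkylation with in situ Finkelstein activation), in which the soft stabilised anion prefers substitution to E2 elimination of the primary bromide; the new α-stereocentre forms racemic and is erased in step 2.

Step 2
Reactants: 3 phosphonate (2.1 equiv); 4 glyoxal (40 wt % in water)
Product: 6 diethyl (2E,4E)-2,5-bis[2-(2-methoxyphenyl)ethyl]hexa-2,4-dienedioate, via mono-olefinated aldehyde ester 5 (not isolated)
Conditions: K2CO3 (conc. aq.), THF, 0 °C → rt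
Reagents that add atoms: none
Why: Twofold Horner–Wadsworth–Emmons olefination in a carbonate/water medium that accepts glyoxal in its commercial hydrated form; reversible addition of the stabilised anion and the preference of the ester for the position trans to the growing diene favour E at both alkenes, and minor Z isomers are removed by chromatography or crystallisation.

Step 3
Reactants: 6 dienedioate
Product: 7 (2E,4E)-2,5-bis[2-(2-methoxyphenyl)ethyl]hexa-2,4-diene-1,6-diol
Conditions: iBu2AlH (5 equiv), CH2Cl2, −78 → 0 °C; aq. potassium sodium tartrate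
Reagents that add atoms: none
Why: Ester-to-allylic-alcohol reduction with iBu2AlH proceeds by clean 1,2-hydride delivery and leaves the diene geometry and the aryl methyl ethers untouched.

Step 4
Reactants: 7 dienediol
Product: 8 (2E,4E)-2,5-bis[2-(2-methoxyphenyl)ethyl]hexa-2,4-dienedial
Conditions: MnO2 (activated, excess), CH2Cl2, rt
Reagents that add atoms: none
Why: Heterogeneous MnO2 oxidation is selective for allylic alcohols and stops at the aldehyde, and the E-enal is also the thermodynamic isomer, so the geometry is kept.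

Step 5
Reactants: 8 dienedial; 9 ethynylmagnesium bromide (0.5 M in THF, 3 equiv)
Product: 11 (4E,6E)-4,7-bis[2-(2-methoxyphenyl)ethyl]deca-4,6-diene-1,9-diyne-3,8-diyl bis(2,2-dimethylpropanoate) (rac/meso mixture at C3 and C8), via bis(bromomagnesium alkoxide) 10 (not isolated)
Conditions: 9, THF, 0 °C; then t-BuCOCl (5 equiv), DMAP (cat.), 0 °C → rt
Reagents that add atoms: pivaloyl chloride, CC(C)(C)C(=O)Cl
Why: 1,2-Addition of an alkynyl Grignard reagent to both enal carbonyls followed by acylation of the magnesium alkoxides in the same flask spares isolation of the acid-labile allylic–propargylic diol; the two carbinol stereocentres form without control (rac and meso), which is harmless because both become the sp2 carbon C1 in step 6.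

Step 6
Reactants: 11 bis(3-pivaloyloxy-1,4-enyne)
Product: 13 2,2'-dihydroxy-6,6'-bis[2-(2-methoxyphenyl)ethyl]-[1,1'-biphenyl]-4,4'-diyl bis(2,2-dimethylpropanoate) (racemic axis), via mono-annulated aryl enyne 12 (not isolated)
Conditions: [RhCl(CO)2]2 (10 mol %), CO (50–80 bar, pressure vessel), ClCH2CH2Cl (0.02 M), 80 °C
Reagents that add atoms: carbon monoxide, [C-]#[O+]
Why: Monovalent rhodium binds a terminal alkyne, the pivalate carbonyl oxygen attacks the internal alkyne carbon, and collapse of the resulting dioxolenium moves the ester from the carbinol carbon (future C1) to that carbon (future C2), leaving a rhodium carbene at the former terminus (future C3) conjugated through C2=C1 with the C6=C5 alkene. Each ring closes in the same mode, a six-membered [5+1] carbocyclisation: the rhodatriene closes onto the diene CH (C5) to a rhodacyclohexadiene, CO inserts, reductive elimination completes C3–C4 and C4–C5, and the cyclohexadienone enolises to the C4 phenol. The closest known reaction type is the rhodium-catalysed carbonylative [5+1] cycloaddition of 3-acyloxy-1,4-enynes to resorcinol monoesters, and once the first ring is formed the remaining unit of 12 is a β-aryl enyne, a usual substrate of that reaction. No stereocentre is created: both carbinol centres become sp2, so the rac/meso mixture converges, and the C5–C5' axis forms racemic. The step needs a 1,2- rather than a 1,3-acyloxy shift and capture of the metallacycle by CO rather than by a second alkyne; the unsubstituted alkyne terminus and the bulky, poorly ionising pivalate secure the first, CO pressure and high dilution the second. The E geometry of both alkenes places only hydrogen on the inner side of each closing terminus and keeps the new phenol remote from the surviving pivalate, and the order of the chain atoms fixes the position of every ring substituent.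

Step 7
Reactants: 13 bis(resorcinol monopivalate)
Product: 14 6,6'-bis[2-(2-methoxyphenyl)ethyl]-[1,1'-biphenyl]-2,2',4,4'-tetrol
Conditions: NaOMe (6 equiv), MeOH–THF, rt, Ar; then 1 M HCl
Reagents that add atoms: none
Why: Base-mediated transesterification (methanolysis) of an aryl ester, fast even for a pivalate because phenoxide is a good leaving group; the aryl methyl ethers are inert and exclusion of air protects the phenoxides.

Step 8
Reactants: 14 tetraphenol
Product: 15 2,2',4,4'-tetrakis(methoxymethoxy)-6,6'-bis[2-(2-methoxyphenyl)ethyl]-1,1'-biphenyl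
Conditions: NaH, MOMCl, DMF, 0 °C → rt
Reagents that add atoms: chloromethyl methyl ether, COCCl
Why: Williamson-type O-alkylation of the four sodium phenoxides with the hard electrophile MOMCl gives acetals that withstand n-BuLi and direct it.

Step 9
Reactants: 15 tetra-MOM ether
Product: 17 2,2',4,4'-tetrakis(methoxymethoxy)-6,6'-bis[2-(2-methoxyphenyl)ethyl]-3,3'-dimethyl-1,1'-biphenyl, via 3,3'-dilithio biaryl 16 (not isolated)
Conditions: n-BuLi (3 equiv), THF, 0 °C → rt; then MeI, −78 °C → rt
Reagents that add atoms: iodomethane, CI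
Why: Directed ortho-metalation: C3–H lies between two chelating OMOM groups and is lithiated far faster than C1–H (one director, alkyl neighbour) or the positions next to the single OMe of the outer rings, and each aryllithium is then methylated by SN2 attack on MeI.

Step 10
Reactants: 17 dimethylated tetra-MOM ether
Product: 18 6,6'-bis[2-(2-methoxyphenyl)ethyl]-3,3'-dimethyl-[1,1'-biphenyl]-2,2',4,4'-tetrol
Conditions: HCl (conc., cat.), MeOH, 50 °C, Ar
Reagents that add atoms: none
Why: Acid-catalysed acetal exchange removes all four MOM groups, methanol trapping the methoxymethyl cation as dimethoxymethane so that the free C1 position is not alkylated, while the aryl methyl ethers survive.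

Step 11
Reactants: 18 bis(2-methylresorcinol)
Product: 19 4,4'-dihydroxy-2,2'-bis[2-(2-methoxyphenyl)ethyl]-5,5'-dimethyl-[1,1'-bi(cyclohexa-1,4-diene)]-3,3',6,6'-tetrone (target CNP0293637.0)
Conditions: (KSO3)2NO (5 equiv), KH2PO4 buffer (pH 6–7), acetone–H2O, rt; then dil. HCl
Reagents that add atoms: potassium nitrosodisulfonate (KSO3)2NO, [K+].[K+].[O]N(S(=O)(=O)[O-])S(=O)(=O)[O-]
Why: Teuber oxidation: the nitroxyl radical abstracts hydrogen from the C4 phenol and a second equivalent delivers oxygen to the para carbon C1, the only unsubstituted position of each inner ring, so that loss of imidodisulfonate gives the 1,4-quinone with the C2 hydroxyl retained; the outer anisole rings carry no free OH and are not attacked.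

**Compound list**

1 | triethyl phosphonoacetate | CCOC(=O)CP(=O)(OCC)OCC | starting material
2 | 2-(2-methoxyphenyl)ethyl bromide | COc1ccccc1CCBr | starting material
3 | ethyl 2-(diethoxyphosphoryl)-4-(2-methoxyphenyl)butanoate (racemic) | CCOC(=O)C(CCc1ccccc1OC)P(=O)(OCC)OCC | intermediate
4 | glyoxal | O=CC=O | starting material
5 | ethyl (2E)-2-[2-(2-methoxyphenyl)ethyl]-4-oxobut-2-enoate (not isolated) | CCOC(=O)/C(CCc1ccccc1OC)=C/C=O | intermediate
6 | diethyl (2E,4E)-2,5-bis[2-(2-methoxyphenyl)ethyl]hexa-2,4-dienedioate | CCOC(=O)/C(CCc1ccccc1OC)=C/C=C(\CCc1ccccc1OC)C(=O)OCC | intermediate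
7 | (2E,4E)-2,5-bis[2-(2-methoxyphenyl)ethyl]hexa-2,4-diene-1,6-diol | OC/C(CCc1ccccc1OC)=C/C=C(\CCc1ccccc1OC)CO | intermediate
8 | (2E,4E)-2,5-bis[2-(2-methoxyphenyl)ethyl]hexa-2,4-dienedial | O=C/C(CCc1ccccc1OC)=C/C=C(\CCc1ccccc1OC)C=O | intermediate
9 | ethynylmagnesium bromide | C#C[Mg]Br | starting material
10 | bis(bromomagnesium alkoxide) of the (4E,6E)-diene-1,9-diyne-3,8-diol (not isolated) | C#CC(O[Mg]Br)/C(CCc1ccccc1OC)=C/C=C(\CCc1ccccc1OC)C(O[Mg]Br)C#C | intermediate
11 | (4E,6E)-4,7-bis[2-(2-methoxyphenyl)ethyl]deca-4,6-diene-1,9-diyne-3,8-diyl bis(2,2-dimethylpropanoate), rac/meso mixture | C#CC(OC(=O)C(C)(C)C)/C(CCc1ccccc1OC)=C/C=C(\CCc1ccccc1OC)C(OC(=O)C(C)(C)C)C#C | intermediate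
12 | (4E)-5-{2-hydroxy-6-[2-(2-methoxyphenyl)ethyl]-4-(pivaloyloxy)phenyl}-4-[2-(2-methoxyphenyl)ethyl]pent-4-en-1-yn-3-yl pivalate (not isolated) | C#CC(OC(=O)C(C)(C)C)/C(CCc1ccccc1OC)=C/c1c(O)cc(OC(=O)C(C)(C)C)cc1CCc1ccccc1OC | intermediate
13 | 2,2'-dihydroxy-6,6'-bis[2-(2-methoxyphenyl)ethyl]-[1,1'-biphenyl]-4,4'-diyl bis(2,2-dimethylpropanoate) | CC(C)(C)C(=O)Oc1cc(O)c(-c2c(O)cc(OC(=O)C(C)(C)C)cc2CCc2ccccc2OC)c(CCc2ccccc2OC)c1 | intermediate
14 | 6,6'-bis[2-(2-methoxyphenyl)ethyl]-[1,1'-biphenyl]-2,2',4,4'-tetrol | COc1ccccc1CCc1cc(O)cc(O)c1-c1c(O)cc(O)cc1CCc1ccccc1OC | intermediate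
15 | 2,2',4,4'-tetrakis(methoxymethoxy)-6,6'-bis[2-(2-methoxyphenyl)ethyl]-1,1'-biphenyl | COCOc1cc(OCOC)c(-c2c(OCOC)cc(OCOC)cc2CCc2ccccc2OC)c(CCc2ccccc2OC)c1 | intermediate
16 | 3,3'-dilithio derivative of 15 (not isolated) | COCOc1c([Li])c(OCOC)c(-c2c(OCOC)c([Li])c(OCOC)cc2CCc2ccccc2OC)c(CCc2ccccc2OC)c1 | intermediate
17 | 2,2',4,4'-tetrakis(methoxymethoxy)-6,6'-bis[2-(2-methoxyphenyl)ethyl]-3,3'-dimethyl-1,1'-biphenyl | COCOc1c(C)c(OCOC)c(-c2c(OCOC)c(C)c(OCOC)cc2CCc2ccccc2OC)c(CCc2ccccc2OC)c1 | intermediate
18 | 6,6'-bis[2-(2-methoxyphenyl)ethyl]-3,3'-dimethyl-[1,1'-biphenyl]-2,2',4,4'-tetrol | Oc1c(C)c(O)c(-c2c(O)c(C)c(O)cc2CCc2ccccc2OC)c(CCc2ccccc2OC)c1 | intermediate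
19 | 4,4'-dihydroxy-2,2'-bis[2-(2-methoxyphenyl)ethyl]-5,5'-dimethyl-[1,1'-bi(cyclohexa-1,4-diene)]-3,3',6,6'-tetrone | COc1ccccc1CCC1=C(C2=C(CCc3ccccc3OC)C(=O)C(O)=C(C)C2=O)C(=O)C(C)=C(O)C1=O | target

**Totals.** Total step count: 11. Longest linear sequence: 11 steps (1 or 2 → 19).

**Steps most likely to fail**

Step 6.
- The reaction may stall after the first ring closure, because the second carbene must close onto an alkene carbon that now bears a 2,6-disubstituted aryl group.
- A 1,3-acyloxy shift, ionisation of the doubly activated pivalate, slippage of the allyl-type rhodacycle along the diene, or alkyne oligomerisation may compete.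
- The fallback sets out from 2 and makes the axis by aryl–aryl coupling.
- Zinc insertion (Zn dust, LiCl, THF) should give 2-(2-methoxyphenyl)ethylzinc bromide F1.
- Commercial 5-bromoresorcinol is protected (NaH, MOMCl, DMF) as 1-bromo-3,5-bis(methoxymethoxy)benzene F2.
- Negishi coupling of the two (Pd(OAc)2, SPhos, THF) should give the bibenzyl 1,3-bis(methoxymethoxy)-5-[2-(2-methoxyphenyl)ethyl]benzene F3.
- NIS in MeCN should iodinate the more electron-rich ring ortho to the chain and para to an OMOM group, giving 2-iodo-1,5-bis(methoxymethoxy)-3-[2-(2-methoxyphenyl)ethyl]benzene F4.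
- Ullmann homocoupling (Cu powder, DMF, 140 °C) returns to the route at 15.

Step 2.
- E selectivity may erode at either olefination.
- Hydrated glyoxal may be lost to base-induced disproportionation or oligomerisation.
- The phosphonate anion may add in conjugate fashion to the transient oxo-enoate.
- The fallback sets out from 3 and builds the diene one alkene at a time from a mono-protected glyoxal.
- Olefination of commercial 2,2-dimethoxyacetaldehyde (NaH, THF, 0 °C) should give ethyl (2E)-4,4-dimethoxy-2-[2-(2-methoxyphenyl)ethyl]but-2-enoate F5, whose geometrical isomers can be separated.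
- Mild hydrolysis (aq. CF3CO2H, CH2Cl2) releases 5, now isolated.
- A second anhydrous olefination with 3 (NaH, THF, −78 → 0 °C) returns to the route at 6.

Step 11.
- The second ring may be oxidised incompletely, phenoxyl radicals may couple, or the hydroxyquinone may degrade in the aqueous buffer; the low solubility of the lipophilic tetraphenol aggravates all three.
- The fallback sets out from 17 and installs the C1 oxygen by ionic chemistry before deprotection.
- NBS (MeCN, 0 °C) should brominate the only free position of each inner ring to the 5,5'-dibromide of 17 F6.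
- Bromine–lithium exchange (n-BuLi, THF, −78 °C) gives the 5,5'-dilithio compound F7.
- B(OMe)3 converts it into the 5,5'-bis(dimethyl boronate) F8.
- H2O2/NaOH gives the 5,5'-diol F9.
- HCl in MeOH under argon frees 6,6'-bis[2-(2-methoxyphenyl)ethyl]-3,3'-dimethyl-[1,1'-biphenyl]-2,2',4,4',5,5'-hexol F10.
- This hydroxyhydroquinone is dehydrogenated by Ag2O (Et2O, rt), arriving at 19.

**Further compounds**

F1 | step 6 | 2-(2-methoxyphenyl)ethylzinc bromide | COc1ccccc1CC[Zn]Br
F2 | step 6 | 1-bromo-3,5-bis(methoxymethoxy)benzene | COCOc1cc(Br)cc(OCOC)c1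
F3 | step 6 | 1,3-bis(methoxymethoxy)-5-[2-(2-methoxyphenyl)ethyl]benzene | COCOc1cc(CCc2ccccc2OC)cc(OCOC)c1
F4 | step 6 | 2-iodo-1,5-bis(methoxymethoxy)-3-[2-(2-methoxyphenyl)ethyl]benzene | COCOc1cc(OCOC)c(I)c(CCc2ccccc2OC)c1
F5 | step 2 | ethyl (2E)-4,4-dimethoxy-2-[2-(2-methoxyphenyl)ethyl]but-2-enoate | CCOC(=O)/C(CCc1ccccc1OC)=C/C(OC)OC
F6 | step 11 | 5,5'-dibromo-2,2',4,4'-tetrakis(methoxymethoxy)-6,6'-bis[2-(2-methoxyphenyl)ethyl]-3,3'-dimethyl-1,1'-biphenyl | COCOc1c(C)c(OCOC)c(-c2c(OCOC)c(C)c(OCOC)c(Br)c2CCc2ccccc2OC)c(CCc2ccccc2OC)c1Br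
F7 | step 11 | 5,5'-dilithio analogue of F6 | COCOc1c(C)c(OCOC)c(-c2c(OCOC)c(C)c(OCOC)c([Li])c2CCc2ccccc2OC)c(CCc2ccccc2OC)c1[Li]
F8 | step 11 | 5,5'-bis(dimethoxyboryl) analogue of F6 | COCOc1c(C)c(OCOC)c(-c2c(OCOC)c(C)c(OCOC)c(B(OC)OC)c2CCc2ccccc2OC)c(CCc2ccccc2OC)c1B(OC)OC
F9 | step 11 | 5,5'-dihydroxy analogue of F6 | COCOc1c(C)c(OCOC)c(-c2c(OCOC)c(C)c(OCOC)c(O)c2CCc2ccccc2OC)c(CCc2ccccc2OC)c1O
F10 | step 11 | 6,6'-bis[2-(2-methoxyphenyl)ethyl]-3,3'-dimethyl-[1,1'-biphenyl]-2,2',4,4',5,5'-hexol | Oc1c(C)c(O)c(-c2c(O)c(C)c(O)c(O)c2CCc2ccccc2OC)c(CCc2ccccc2OC)c1O
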